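**Plan**

- Numbering: phthalide positions, primed for the hydroxylated unit; target 18 is (Z,Z′)-(6S,7R,4′R,6′R,7′S). Retrosynthesis: the C6′ alcohol comes from its ketone; each (Z)-butylidene butenolide is cut at the lactone C–O and C1–C7a bonds (carbon monoxide) and at C3–C3a (pentanoyl), leaving two ring ketones; the C6–H/C7–H pair is traced to an enone C=C.
- The tricyclic enone ketol is then cut at C7′–C6′ and C7–C4′ in one stroke to a 3-substituted cyclohexenone with an (E)-enone acetal side chain, itself cut at C3a′=C4′ (Wittig) and C6–C7′ (vinylogous ester transposition).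
- Forward: ring A is bought as 3-ethoxycyclohexenone; one pot closes the C7–C4′ ring and then the C7′–C6′ ring, completing the bicyclo[2.2.2]octene; the enone is hydrogenated and both butenolide rings are annulated at the same time.
- Enabling feature: the CH2 that becomes C7′ lies between the enone β-carbon C6 of ring A and the side-chain ketone C7a′. Its anion is a vinylogous 1,3-diketonate with carbon termini C7 and C7′, and the chain carries an enone β-carbon (C4′) and a masked aldehyde (C6′) in the matching 1,3 relation.
- Stereochemistry: C4′ and C7′ from a chiral ammonium ion pair in the key step; C6 and C7 from cis hydrogenation on the face of the flat ketone bridge; C6′ last, by hydride attack on the ketone face not covered by ring A; Z alkenes from enol-oxygen acylation, the E alkene from a stabilised ylide.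

Key step: step 4

Assumption: the bridging aldol is drawn as giving the C9 alcohol turned toward the C2 ketone; either C9 epimer serves, because this centre is re-set in steps 11 and 12. Compounds 10–14 use 1,4-ethanonaphthalene numbering (C1 = C7′, C2 = C7a′, C3 = C3a′, C4 = C4′, C4a = C7, C5 = C7a, C6 = C3a, C8a = C6, C9 = C6′).

**Step 1**
Reactants: 1 1-(triphenyl-λ5-phosphanylidene)propan-2-one; 2 3-ethoxycyclohex-2-en-1-one
Product: 4 1-(3-oxocyclohex-1-en-1-yl)-3-(triphenyl-λ5-phosphanylidene)propan-2-one, via tertiary alcohol adduct 3 (not isolated)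
Conditions: n-BuLi (1.05 equiv), THF, −78 °C; 2, −78 to 0 °C; 1 M HCl, 25 °C; then aq. NaHCO3
Reagents that add atoms: none
Why: Stork–Danheiser-type 1,2-addition of the γ-lithiated acyl ylide to the vinylogous ester, then acid-promoted loss of ethanol, transposes the carbonyl and should give the 3-substituted cyclohexenone, the ylide being restored by base.

**Step 2**
Reactants: 5 methyl 3,3-dimethoxypropanoate
Product: 6 3,3-dimethoxypropanal
Conditions: i-Bu2AlH (1.05 equiv), CH2Cl2, −78 °C; aq. potassium sodium tartrate
Reagents that add atoms: none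
Why: Partial reduction of the ester at −78 °C stops at the tetrahedral aluminium hemiacetal, which releases the aldehyde on hydrolysis.

**Step 3**
Reactants: 4 1-(3-oxocyclohex-1-en-1-yl)-3-(triphenyl-λ5-phosphanylidene)propan-2-one; 6 3,3-dimethoxypropanal
Product: 7 (E)-6,6-dimethoxy-1-(3-oxocyclohex-1-en-1-yl)hex-3-en-2-one
Conditions: CH2Cl2, 25 °C; product used without delay
Reagents that add atoms: none
Why: Wittig olefination with the stabilised acyl ylide needs no added base, so the β-acetal aldehyde should not eliminate, and stabilised ylides give the (E)-enone.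

**Step 4**
Reactants: 7 (E)-6,6-dimethoxy-1-(3-oxocyclohex-1-en-1-yl)hex-3-en-2-one
Product: 10 (1R,4S,9S)-9-hydroxy-3,4,7,8-tetrahydro-1H-1,4-ethanonaphthalene-2,5(6H)-dione, via acetal dione 8 (not isolated), via aldehyde dione 9 (not isolated)
Conditions: O-allyl-N-(9-anthracenylmethyl)cinchonidinium or -cinchoninium bromide (10 mol %, pseudoenantiomer chosen for the 4S configuration of 10), Cs2CO3 (20 mol %), toluene, −40 °C; then 2 M HCl, THF, 0 to 25 °C, one pot
Reagents that add atoms: water, O
Why: Proposed new method: Cs2CO3 removes a proton from the CH2 between the ring-A enone β-carbon and the side-chain ketone, and the cross-conjugated 2-oxidotriene, ion-paired with the chiral ammonium cation, closes the C4–C4a bond by a disrotatory 6π-electrocyclisation (formally a 6-endo-trig intramolecular Michael addition of the enone α-carbon to the side-chain enone) to give 8 after proton shift; aqueous acid then unmasks aldehyde 9, whose ring-ketone enol adds through C1 to the aldehyde carbon (6-(enolendo)-exo-trig aldol), closing the second six-membered ring and with it the bicyclo[2.2.2]octene. The closest known reaction types are cinchona-ammonium phase-transfer-catalysed enantioselective electrocyclisations and intramolecular Michael additions of delocalised carbanions, base-promoted 6π closure of oxidotrienes, and acid-promoted bridging aldol closures of 4-(2-oxoethyl)cyclohexanones; what is new is asymmetric ion-pair control of an all-carbon 6π closure of a cross-conjugated trienolate. The helical s-cis,Z,s-cis trienolate has two enantiomeric coiling senses and, with the fixed (E)-alkene, each sense gives one configuration at C4, so a cation that binds one coil should set C4 (S); C1 is then fixed by the geometry of bridging, and C9 by a hydrogen-bonded closed transition state that turns the new hydroxyl toward the C2 ketone. The step needs carbon–carbon bonding at C4a and C1 only: carbonate can form only the anion between the two carbonyl systems, whose carbon termini are exactly these two atoms, and the acetal keeps the aldehyde latent until the first ring exists. The main competitor is a vinylogous aldol condensation from the ring-A γ-methylene (C8) in the acid stage, which the far higher enol content at C1 and the low temperature should hold back.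

**Step 5**
Reactants: 10 (1R,4S,9S)-9-hydroxy-3,4,7,8-tetrahydro-1H-1,4-ethanonaphthalene-2,5(6H)-dione
Product: 11 (1R,4S,9S)-9-[(tert-butyldimethylsilyl)oxy]-3,4,7,8-tetrahydro-1H-1,4-ethanonaphthalene-2,5(6H)-dione
Conditions: t-BuMe2SiOTf (1.2 equiv), 2,6-lutidine, CH2Cl2, −78 °C
Reagents that add atoms: tert-butyldimethylsilyl trifluoromethanesulfonate, CC(C)(C)[Si](C)(C)OS(=O)(=O)C(F)(F)F
Why: Silylation of the secondary alcohol with the silyl triflate is fast at −78 °C and blocks retro-aldol opening of the β-ketol in the later base steps.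

**Step 6**
Reactants: 11 (1R,4S,9S)-9-[(tert-butyldimethylsilyl)oxy]-3,4,7,8-tetrahydro-1H-1,4-ethanonaphthalene-2,5(6H)-dione
Product: 12 (1R,4S,4aS,8aS,9S)-9-[(tert-butyldimethylsilyl)oxy]octahydro-1,4-ethanonaphthalene-2,5-dione
Conditions: H2 (5 atm), 10% Pd/C, EtOAc, 25 °C
Reagents that add atoms: none
Why: Heterogeneous hydrogenation of the strained tetrasubstituted enone C=C should add both hydrogens cis from the face flanked by the flat C2 ketone bridge, not the CH(OSi)–CH2 bridge, which sets C4a and C8a and turns ring A toward the oxygenated bridge; the ring fusion can only be cis, so C4a cannot drift by enolisation.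

**Step 7**
Reactants: 12 (1R,4S,4aS,8aS,9S)-9-[(tert-butyldimethylsilyl)oxy]octahydro-1,4-ethanonaphthalene-2,5-dione
Product: 13 bis(β-diketone): 12 with pentanoyl groups at C3 and C6 (shown as the ring enols)
Conditions: LiN(i-Pr)2 (4.4 equiv), THF, −78 °C; 1-(1H-benzotriazol-1-yl)pentan-1-one (2.4 equiv), −78 to 0 °C; aq. NH4Cl
Reagents that add atoms: 1-(1H-benzotriazol-1-yl)pentan-1-one, CCCCC(=O)n1nnc2ccccc12
Why: Claisen-type C-acylation of the two kinetic lithium enolates with an N-acylbenzotriazole; deprotonation occurs at the methylene C6 rather than the methine C4a, and at C3 because C1 is a bridgehead.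

**Step 8**
Reactants: 13 bis(β-diketone)
Product: 14 bis(enol triflate): 13 with the C2 and C5 enol oxygens as trifluoromethanesulfonates (endocyclic C2=C3 and C5=C6)
Conditions: Tf2O (2.4 equiv), Et3N (3 equiv), CH2Cl2, −78 °C
Reagents that add atoms: trifluoromethanesulfonic anhydride, O=S(=O)(OS(=O)(=O)C(F)(F)F)C(F)(F)F
Why: O-sulfonylation of each 2-acyl ketone at the ring-enol oxygen, the dominant enol of 2-acyl six-membered-ring ketones, should give the endocyclic β-triflyloxy enones with the acyl group held cis by the ring.

**Step 9**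
Reactants: 14 bis(enol triflate)
Product: 15 tert-butyldimethylsilyl ether of 6′-epi-18, (6S,7R,4′R,6′S,7′S)
Conditions: Pd(PPh3)4 (10 mol %), CO (1 atm), Et3N (3 equiv), MeCN, 60 °C
Reagents that add atoms: carbon monoxide, [C-]#[O+]
Why: Carbonylative lactonisation: oxidative addition of zerovalent palladium to each vinyl triflate, CO insertion and capture of the acylpalladium by the enol oxygen of the neighbouring pentanoyl group should close both butenolides, with the (Z)-butylidene geometry that keeps the propyl group away from the ring.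

**Step 10**
Reactants: 15 tert-butyldimethylsilyl ether of 6′-epi-18
Product: 16 6′-epi-18, (6S,7R,4′R,6′S,7′S)
Conditions: HF·pyridine, THF, 0 to 25 °C
Reagents that add atoms: none
Why: Acidic fluoride cleaves the silyl ether without opening the base-sensitive enol lactones.

**Step 11**
Reactants: 16 6′-epi-18
Product: 17 6′-ketone, (6S,7R,4′R,7′S)
Conditions: Dess–Martin periodinane (1.3 equiv), CH2Cl2, 25 °C
Reagents that add atoms: none
Why: Dess–Martin oxidation converts the secondary alcohol to the ketone under neutral conditions and erases the provisional C6′ configuration; the ketone cannot enolise toward the bridgehead.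

**Step 12**
Reactants: 17 6′-ketone
Product: 18 target CNP0289078.2, (Z,Z′)-(6S,7R,4′R,6′R,7′S)
Conditions: NaBH4, CeCl3·7H2O, MeOH/CH2Cl2, −78 °C
Reagents that add atoms: none
Why: Luche reduction is selective for the ketone over the enol lactones, and hydride should enter from the face next to the flat butenolide bridge because the C5 methylene of ring A covers the other face, which sets C6′ (R) with the hydroxyl turned toward ring A.

**Compound list**

1 | 1-(triphenyl-λ5-phosphanylidene)propan-2-one | CC(=O)C=P(c1ccccc1)(c1ccccc1)c1ccccc1 | starting material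
2 | 3-ethoxycyclohex-2-en-1-one | CCOC1=CC(=O)CCC1 | starting material
3 | 1-(3-ethoxy-1-hydroxycyclohex-2-en-1-yl)-3-(triphenyl-λ5-phosphanylidene)propan-2-one (racemic) | CCOC1=CC(O)(CC(=O)C=P(c2ccccc2)(c2ccccc2)c2ccccc2)CCC1 | intermediate
4 | 1-(3-oxocyclohex-1-en-1-yl)-3-(triphenyl-λ5-phosphanylidene)propan-2-one | O=C1C=C(CC(=O)C=P(c2ccccc2)(c2ccccc2)c2ccccc2)CCC1 | intermediate
5 | methyl 3,3-dimethoxypropanoate | COC(=O)CC(OC)OC | starting material
6 | 3,3-dimethoxypropanal | O=CCC(OC)OC | intermediate
7 | (E)-6,6-dimethoxy-1-(3-oxocyclohex-1-en-1-yl)hex-3-en-2-one | O=C1C=C(CC(=O)/C=C/CC(OC)OC)CCC1 | intermediate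
8 | (8S)-8-(2,2-dimethoxyethyl)-3,4,7,8-tetrahydronaphthalene-1,6(2H,5H)-dione | O=C1CCCC2=C1[C@@H](CC(OC)OC)CC(=O)C2 | intermediate
9 | 2-[(1S)-3,8-dioxo-1,2,3,4,5,6,7,8-octahydronaphthalen-1-yl]acetaldehyde | O=C1CCCC2=C1[C@@H](CC=O)CC(=O)C2 | intermediate
10 | (1R,4S,9S)-9-hydroxy-3,4,7,8-tetrahydro-1H-1,4-ethanonaphthalene-2,5(6H)-dione | O=C1CCCC2=C1[C@@H]3CC(=O)[C@H]2[C@@H](O)C3 | intermediate
11 | (1R,4S,9S)-9-[(tert-butyldimethylsilyl)oxy]-3,4,7,8-tetrahydro-1H-1,4-ethanonaphthalene-2,5(6H)-dione | O=C1CCCC2=C1[C@@H]3CC(=O)[C@H]2[C@@H](O[Si](C)(C)C(C)(C)C)C3 | intermediate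
12 | (1R,4S,4aS,8aS,9S)-9-[(tert-butyldimethylsilyl)oxy]octahydro-1,4-ethanonaphthalene-2,5-dione | O=C2CCC[C@@H]1[C@H]3C(=O)C[C@H](C[C@@H]3O[Si](C)(C)C(C)(C)C)[C@H]21 | intermediate
13 | 12 bearing pentanoyl groups at C3 and C6, drawn as the C2 and C5 ring enols; stereocentres as in 12 | OC2=C(C(=O)CCCC)CC[C@@H]1[C@H]3C(O)=C(C(=O)CCCC)[C@H](C[C@@H]3O[Si](C)(C)C(C)(C)C)[C@H]21 | intermediate
14 | bis(trifluoromethanesulfonate) of the C2 and C5 ring enols of 13; stereocentres as in 12 | FC(F)(F)S(=O)(=O)OC2=C(C(=O)CCCC)CC[C@@H]1[C@H]3C(OS(=O)(=O)C(F)(F)F)=C(C(=O)CCCC)[C@H](C[C@@H]3O[Si](C)(C)C(C)(C)C)[C@H]21 | intermediate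
15 | tert-butyldimethylsilyl ether of 6′-epi-18: (Z,Z′)-bis-butylidene bis-butenolide, (6S,7R,4′R,6′S,7′S) | CCC/C=C1\OC(=O)C2=C1CC[C@@H]1[C@H]3C4=C(/C(=C/CCC)OC4=O)[C@H](C[C@@H]3O[Si](C)(C)C(C)(C)C)[C@H]21 | intermediate
16 | 6′-epi-18, (6S,7R,4′R,6′S,7′S), hydroxyl turned toward the butenolide bridge | CCC/C=C1\OC(=O)C2=C1CC[C@@H]1[C@H]3C4=C(/C(=C/CCC)OC4=O)[C@H](C[C@@H]3O)[C@H]21 | intermediate
17 | 6′-oxo compound, (6S,7R,4′R,7′S) | CCC/C=C1\OC(=O)C2=C1CC[C@@H]1[C@H]3C4=C(/C(=C/CCC)OC4=O)[C@H](CC3=O)[C@H]21 | intermediate
18 | CNP0289078.2: (Z,Z′)-bis(3-butylidene) phthalide dimer linked C6–C7′ and C7–C4′, 6′-hydroxy, (6S,7R,4′R,6′R,7′S), hydroxyl and ring A on the same side of the bicyclo[2.2.2]octene | CCC/C=C1\OC(=O)C2=C1CC[C@@H]1[C@H]3C4=C(/C(=C/CCC)OC4=O)[C@H](C[C@H]3O)[C@H]21 | target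

Total step count: 12. Longest linear sequence: 11 steps (steps 1 and 3–12, from compound 2).

**Steps most likely to fail**

Step 4 (carries the label). The ion pair may fail to distinguish the two coiling senses of the trienolate, or uncatalysed thermal closure may compete, so that the enantiomeric purity is low; in the acid stage the vinylogous condensation from C8 may overtake the bridging aldol. The fallback uses known chemistry, sets out from 7 and comes back at 10. Compound 7 is treated with 1,8-diazabicyclo[5.4.0]undec-7-ene (10 mol %) in toluene, which should give the racemic acetal dione F1. The same 2 M HCl treatment should then pass through the racemic aldehyde F2 to the racemic ketol F3. Dess–Martin oxidation of F3 should give the triketone 3,4,7,8-tetrahydro-1H-1,4-ethanonaphthalene-2,5,9(6H)-trione F4, which is achiral because its two bridge ketones are mirror-related through the plane of the enone ring. Enantioselective mono-reduction of one of these enantiotopic ketones with (R)-2-methyl-CBS-oxazaborolidine (10 mol %) and catecholborane at −78 °C, hydride entering from the side of the alkene bridge, should return to 10; a diastereomeric alcohol, if formed, would be removed by chromatography before going on.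

Step 8. Sulfonylation may occur at the side-chain enol oxygen instead of the ring oxygen, which would lead to the wrong lactone orientation. The fallback sets out from 12 and comes back at 15. The bis-enolate of 12 (LiN(SiMe3)2, THF, −78 °C) is alkynylated with 1-(pent-1-yn-1-yl)-1,2-benziodoxol-3(1H)-one to the bis(α-pentynyl ketone) F5. Each ring now has a single carbonyl, so KN(SiMe3)2 and N-phenylbis(trifluoromethanesulfonimide) should give the bis(enyne triflate) F6 without ambiguity, enolisation going toward the propargylic carbon. Hydroxycarbonylation (Pd(PPh3)4, CO, H2O, Et3N, DMF) should give the bis(enynoic acid) F7. AgNO3 (10 mol %) in acetone should then close both rings by anti 5-exo-dig addition of the acids to the alkynes, giving the (Z)-butylidene butenolides of 15.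

Step 6. The tetrasubstituted alkene may reduce slowly, and delivery of hydrogen may not discriminate well between the two faces. The fallback sets out from 11 and comes back at 12, and it makes no compound outside the list (F0). The enone is reduced by conjugate hydride addition with [(Ph3P)CuH]6 in wet toluene at 25 °C. The bulky copper hydride should attack C8a from the face of the flat ketone bridge, and the resulting enolate is protonated at C4a on work-up to the only possible, cis-fused ketone.

**Further compounds**

F1 | step 4 | racemic 8-(2,2-dimethoxyethyl)-3,4,7,8-tetrahydronaphthalene-1,6(2H,5H)-dione | O=C1CCCC2=C1[C@@H](CC(OC)OC)CC(=O)C2.O=C1CCCC2=C1[C@H](CC(OC)OC)CC(=O)C2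
F2 | step 4 | racemic 2-(3,8-dioxo-1,2,3,4,5,6,7,8-octahydronaphthalen-1-yl)acetaldehyde | O=C1CCCC2=C1[C@@H](CC=O)CC(=O)C2.O=C1CCCC2=C1[C@H](CC=O)CC(=O)C2
F3 | step 4 | racemic (1R*,4S*,9S*)-9-hydroxy-3,4,7,8-tetrahydro-1H-1,4-ethanonaphthalene-2,5(6H)-dione | O=C1CCCC2=C1[C@@H]3CC(=O)[C@H]2[C@@H](O)C3.O=C1CCCC2=C1[C@H]3CC(=O)[C@@H]2[C@H](O)C3
F4 | step 4 | 3,4,7,8-tetrahydro-1H-1,4-ethanonaphthalene-2,5,9(6H)-trione (achiral) | O=C1CCCC2=C1C1CC(=O)C2C(=O)C1
F0 | step 6 | none | none
F5 | step 8 | 12 bearing pent-1-yn-1-yl groups at C3 and C6 (epimers at these two carbons) | O=C2C(C#CCCC)CC[C@@H]1[C@H]3C(=O)C(C#CCCC)[C@H](C[C@@H]3O[Si](C)(C)C(C)(C)C)[C@H]21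
F6 | step 8 | bis(trifluoromethanesulfonate) of the C2 and C5 enols of F5 | FC(F)(F)S(=O)(=O)OC2=C(C#CCCC)CC[C@@H]1[C@H]3C(OS(=O)(=O)C(F)(F)F)=C(C#CCCC)[C@H](C[C@@H]3O[Si](C)(C)C(C)(C)C)[C@H]21
F7 | step 8 | 2,5-dicarboxylic acid from F6 (carboxyl groups in place of the two triflates) | OC(=O)C2=C(C#CCCC)CC[C@@H]1[C@H]3C(C(O)=O)=C(C#CCCC)[C@H](C[C@@H]3O[Si](C)(C)C(C)(C)C)[C@H]21
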